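## Retrosynthetic overview

1. Target 32 ⇐ removal of four MOM ethers ⇐ flavanone 31 ⇐ rhodium-catalysed asymmetric 1,4-arylation of chromone 24 (rings A and C) with boronic acid 30 (ring B, from catechol); this sets C2.
2. Chromone 24 ⇐ ring C closed by the single SEM-masked phenol oxygen onto ynone 21 ⇐ ring-A arene 14 + Weinreb ynamide 18.
3. Ring A ⇐ resorcinol: C-prenylation between the two MOM ethers, iridium C–H borylation/oxidation for the third oxygen (future O1), then two ortho-lithiations at its flanks. This symmetry fixes prenyl at C6 and the side chain at C8.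
4. Side-chain stereocentre ⇐ Sharpless epoxidation of prenol (epoxy triflate 11), then epoxide-to-allylic-alcohol rearrangement on ring A.
5. Ring order: rings A and B are bought as benzenes; ring C is the only ring formed (step 11), just before the C2–aryl bond is made.

Assumption: the (S,S)-diene is taken to give the 2S flavanone by the facial model known for monovalent-rhodium/diene arylation of cyclic enones; if the sense proves opposite, the (R,R)-diene is used with nothing else changed.

## Route

Step 1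
Reactants: 1 resorcinol
Product: 2 1,3-bis(methoxymethoxy)benzene
Conditions: NaH, MOMCl, DMF, 0 °C to rt
Reagents that add atoms: chloromethyl methyl ether, COCCl
Why: Williamson O-alkylation of both phenols gives the MOM ethers that later direct ortho-lithiation.

Step 2
Reactants: 2 1,3-bis(methoxymethoxy)benzene; 3 prenyl bromide
Product: 5 1,3-bis(methoxymethoxy)-2-(3-methylbut-2-en-1-yl)benzene, via aryllithium 4 (not isolated)
Conditions: n-BuLi, TMEDA, THF, 0 °C; then CuBr·SMe2 (10 mol%), 3, −78 °C to rt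
Reagents that add atoms: n-butyllithium, [Li]CCCC (lithium of 4 only)
Why: directed ortho-metalation occurs at the position between the two OMOM groups, and copper-catalysed SN2 allylation gives the linear prenyl group.

Step 3
Reactants: 5 1,3-bis(methoxymethoxy)-2-(3-methylbut-2-en-1-yl)benzene
Product: 7 3,5-bis(methoxymethoxy)-4-(3-methylbut-2-en-1-yl)phenol, via aryl pinacolboronate 6 (not isolated)
Conditions: [Ir(OMe)(cod)]2 (1.5 mol%), 4,4'-di-tert-butyl-2,2'-bipyridine (3 mol%), B2pin2 (1.0 equiv), THF, 65 °C; then 30% H2O2, aq NaOH, 0 °C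
Reagents that add atoms: bis(pinacolato)diboron, CC1(C)OB(OC1(C)C)B1OC(C)(C)C(C)(C)O1 (boryl group of 6 only); hydrogen peroxide, OO (phenol oxygen of 7)
Why: sterically governed iridium-catalysed aromatic C–H borylation takes the only C–H with no ortho neighbour (para to prenyl), and alkaline peroxide oxidises C–B to C–O without touching the trisubstituted alkene.

Step 4
Reactants: 7 3,5-bis(methoxymethoxy)-4-(3-methylbut-2-en-1-yl)phenol
Product: 8 SEM ether of 7 (trimethyl{2-[(3,5-bis(methoxymethoxy)-4-(3-methylbut-2-en-1-yl)phenoxy)methoxy]ethyl}silane)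
Conditions: NaH, SEMCl, THF, 0 °C to rt
Reagents that add atoms: 2-(trimethylsilyl)ethoxymethyl chloride, C[Si](C)(C)CCOCCl
Why: Williamson etherification marks the oxygen that becomes O1 with a fluoride-labile acetal that directs lithiation like MOM but can be removed in its presence.

Step 5
Reactants: 9 prenol (3-methylbut-2-en-1-ol)
Product: 10 [(2R)-3,3-dimethyloxiran-2-yl]methanol
Conditions: Ti(OiPr)4 (10 mol%), D-(−)-diisopropyl tartrate (12 mol%), t-BuOOH, 4 Å molecular sieves, CH2Cl2, −20 °C
Reagents that add atoms: tert-butyl hydroperoxide, CC(C)(C)OO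
Why: Sharpless asymmetric epoxidation, in which the D-tartrate titanium complex delivers oxygen to the face that gives the 2R epoxy alcohol (about 90–95% ee).

Step 6
Reactants: 10 [(2R)-3,3-dimethyloxiran-2-yl]methanol
Product: 11 [(2R)-3,3-dimethyloxiran-2-yl]methyl trifluoromethanesulfonate
Conditions: Tf2O, 2,6-lutidine, CH2Cl2, −78 °C; cold filtration, used at once
Reagents that add atoms: trifluoromethanesulfonic anhydride, O=S(=O)(OS(=O)(=O)C(F)(F)F)C(F)(F)F
Why: O-sulfonylation of the primary alcohol leaves the stereocentre untouched and gives an electrophile reactive enough at −78 °C.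

Step 7
Reactants: 8 SEM ether of 7; 11 [(2R)-3,3-dimethyloxiran-2-yl]methyl trifluoromethanesulfonate
Product: 13 (2R)-2-{[2,4-bis(methoxymethoxy)-3-(3-methylbut-2-en-1-yl)-6-{[2-(trimethylsilyl)ethoxy]methoxy}phenyl]methyl}-3,3-dimethyloxirane, via aryllithium 12 (not isolated)
Conditions: n-BuLi, TMEDA, THF, 0 °C; then CuBr·SMe2 (10 mol%), 11, −78 to −30 °C
Reagents that add atoms: n-butyllithium, [Li]CCCC (lithium of 12 only)
Why: directed ortho-metalation at one of the two equivalent C–H positions flanked by OSEM and OMOM, then copper-catalysed SN2 displacement of the primary triflate, which outruns attack on the hindered trisubstituted epoxide, so the R centre is carried over unchanged.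

Step 8
Reactants: 13 the (2R)-epoxide
Product: 14 (2R)-1-[2,4-bis(methoxymethoxy)-3-(3-methylbut-2-en-1-yl)-6-{[2-(trimethylsilyl)ethoxy]methoxy}phenyl]-3-methylbut-3-en-2-ol
Conditions: Et2Al(TMP) [from lithium 2,2,6,6-tetramethylpiperidide and Et2AlCl], toluene, 0 °C; then aq potassium sodium tartrate
Reagents that add atoms: none
Why: Yamamoto aluminium-amide epoxide-to-allylic-alcohol rearrangement (syn β-elimination) cleaves the tertiary C–O bond with loss of a methyl proton, so the secondary C–O bond is never broken and the R configuration is retained.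

Step 9
Reactants: 15 ethynyltrimethylsilane; 16 N-methoxy-N-methylcarbamoyl chloride
Product: 18 N-methoxy-N-methyl-3-(trimethylsilyl)prop-2-ynamide, via lithium acetylide 17 (not isolated)
Conditions: n-BuLi, THF, −78 °C; then 16, −78 to 0 °C
Reagents that add atoms: n-butyllithium, [Li]CCCC (lithium of 17 only)
Why: nucleophilic acyl substitution of the carbamoyl chloride by the lithium acetylide gives the Weinreb ynamide.

Step 10
Reactants: 14 the (2R)-allylic alcohol; 18 N-methoxy-N-methyl-3-(trimethylsilyl)prop-2-ynamide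
Product: 21 1-[3-[(2R)-2-hydroxy-3-methylbut-3-en-1-yl]-4,6-bis(methoxymethoxy)-5-(3-methylbut-2-en-1-yl)-2-{[2-(trimethylsilyl)ethoxy]methoxy}phenyl]-3-(trimethylsilyl)prop-2-yn-1-one, via dilithio species 19 (not isolated), via tetrahedral adduct 20 (not isolated)
Conditions: n-BuLi (2.3 equiv), TMEDA, THF, −20 to 0 °C; then 18, −78 to 0 °C; H2O
Reagents that add atoms: n-butyllithium, [Li]CCCC (lithium of 19 and 20 only)
Why: the first equivalent forms the alkoxide and the second performs directed ortho-metalation at the last ring C–H (between OSEM and OMOM), and the Weinreb ketone synthesis stops at the ynone because the chelated adduct survives until work-up.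

Step 11
Reactants: 21 the trimethylsilyl ynone
Product: 24 8-[(2R)-2-hydroxy-3-methylbut-3-en-1-yl]-5,7-bis(methoxymethoxy)-6-(3-methylbut-2-en-1-yl)-4H-chromen-4-one, via enaminone 22 (not isolated), via phenol enaminone 23 (not isolated)
Conditions: Et2NH, EtOH, rt; then TBAF, THF, 60 °C; then AcOH, 50 °C
Reagents that add atoms: diethylamine, CCNCC (in 22 and 23 only; expelled on ring closure)
Why: amine conjugate addition with protodesilylation masks the ynone as a vinylogous amide, fluoride cleaves only the SEM ether, and the freed phenol closes ring C by acid-promoted addition–elimination; because this oxygen is the one flanked by the acyl group and the side chain, the C6/C8 pattern is unambiguous.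

Step 12
Reactants: 25 catechol
Product: 26 1,2-bis(methoxymethoxy)benzene
Conditions: NaH, MOMCl, DMF, 0 °C to rt
Reagents that add atoms: chloromethyl methyl ether, COCCl
Why: Williamson O-alkylation protects both phenols of ring B.

Step 13
Reactants: 26 1,2-bis(methoxymethoxy)benzene
Product: 27 4-bromo-1,2-bis(methoxymethoxy)benzene
Conditions: NBS, MeCN, 0 °C to rt
Reagents that add atoms: N-bromosuccinimide, O=C1CCC(=O)N1Br
Why: electrophilic aromatic bromination goes para to one alkoxy group, the only unhindered activated position.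

Step 14
Reactants: 27 4-bromo-1,2-bis(methoxymethoxy)benzene
Product: 30 [3,4-bis(methoxymethoxy)phenyl]boronic acid, via aryllithium 28 (not isolated), via lithium triisopropoxyborate 29 (not isolated)
Conditions: n-BuLi, THF, −78 °C; B(OiPr)3, −78 °C to rt; then 1 M HCl to pH 5–6
Reagents that add atoms: n-butyllithium, [Li]CCCC (lithium of 28 and 29 only); triisopropyl borate, CC(C)OB(OC(C)C)OC(C)C (boron); water, O (the two B–OH oxygens)
Why: bromine–lithium exchange, borylation and mild hydrolysis of the borate give the boronic acid with the MOM ethers intact.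

Step 15
Reactants: 24 the ring-A chromone; 30 [3,4-bis(methoxymethoxy)phenyl]boronic acid
Product: 31 (2S)-2-[3,4-bis(methoxymethoxy)phenyl]-8-[(2R)-2-hydroxy-3-methylbut-3-en-1-yl]-5,7-bis(methoxymethoxy)-6-(3-methylbut-2-en-1-yl)-2,3-dihydro-4H-chromen-4-one
Conditions: [RhCl(C2H4)2]2 (2.5 mol%), (S,S)-Ph-bod* [(1S,4S)-2,5-diphenylbicyclo[2.2.2]octa-2,5-diene] (5.5 mol%), KOH (0.3 equiv), 30 (3 equiv), 1,4-dioxane/H2O 10:1, 40 °C
Reagents that add atoms: none
Why: Proposed new method: monovalent-rhodium/chiral-diene 1,4-arylation applied to a fully substituted 5,7-dioxygenated 6,8-dialkyl chromone carrying a free allylic alcohol and two olefins, a substrate class on which this reactivity has not been shown. The boronic acid transmetalates to the hydroxorhodium–diene complex, the aryl–rhodium inserts C2=C3 on the face left open by the (S,S)-diene to set 2S under catalyst control irrespective of the remote R centre, and water protonates the oxa-π-allyl rhodium before ring C can open, while unactivated alkenes and the alcohol do not insert. The closest known reaction type is rhodium/diene or rhodium/bisphosphine asymmetric 1,4-addition of arylboronic acids to simple chromones, and the minor diastereomer arising from the ee of 10 is removed by chromatography here.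

Step 16
Reactants: 31 the tetra-MOM flavanone
Product: 32 (2S)-2-(3,4-dihydroxyphenyl)-5,7-dihydroxy-8-[(2R)-2-hydroxy-3-methylbut-3-en-1-yl]-6-(3-methylbut-2-en-1-yl)-2,3-dihydro-4H-chromen-4-one
Conditions: 3 M aq HCl/MeOH/THF (1:10:5), 45 °C
Reagents that add atoms: none
Why: acid-catalysed acetal exchange (MOM methanolysis) frees the four phenols as dimethoxymethane; the acid is dilute and the temperature low so that the isopropenyl carbinol, the prenyl group and the C2 configuration are intended to survive.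

## Compound list

1 | resorcinol (benzene-1,3-diol) | Oc1cccc(O)c1 | starting material
2 | 1,3-bis(methoxymethoxy)benzene | COCOc1cccc(OCOC)c1 | intermediate
3 | prenyl bromide (1-bromo-3-methylbut-2-ene) | CC(C)=CCBr | starting material
4 | [2,6-bis(methoxymethoxy)phenyl]lithium (in situ) | [Li]c1c(OCOC)cccc1OCOC | intermediate
5 | 1,3-bis(methoxymethoxy)-2-(3-methylbut-2-en-1-yl)benzene | COCOc1cccc(OCOC)c1CC=C(C)C | intermediate
6 | 2-[3,5-bis(methoxymethoxy)-4-(3-methylbut-2-en-1-yl)phenyl]-4,4,5,5-tetramethyl-1,3,2-dioxaborolane (in situ) | COCOc1cc(B2OC(C)(C)C(C)(C)O2)cc(OCOC)c1CC=C(C)C | intermediate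
7 | 3,5-bis(methoxymethoxy)-4-(3-methylbut-2-en-1-yl)phenol | COCOc1cc(O)cc(OCOC)c1CC=C(C)C | intermediate
8 | trimethyl{2-[(3,5-bis(methoxymethoxy)-4-(3-methylbut-2-en-1-yl)phenoxy)methoxy]ethyl}silane (SEM ether of 7) | COCOc1cc(OCOCC[Si](C)(C)C)cc(OCOC)c1CC=C(C)C | intermediate
9 | prenol (3-methylbut-2-en-1-ol) | CC(C)=CCO | starting material
10 | [(2R)-3,3-dimethyloxiran-2-yl]methanol | OC[C@H]1OC1(C)C | intermediate
11 | [(2R)-3,3-dimethyloxiran-2-yl]methyl trifluoromethanesulfonate | FC(F)(F)S(=O)(=O)OC[C@H]1OC1(C)C | intermediate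
12 | {2,4-bis(methoxymethoxy)-3-(3-methylbut-2-en-1-yl)-6-{[2-(trimethylsilyl)ethoxy]methoxy}phenyl}lithium (in situ) | [Li]c1c(OCOCC[Si](C)(C)C)cc(OCOC)c(CC=C(C)C)c1OCOC | intermediate
13 | (2R)-2-{[2,4-bis(methoxymethoxy)-3-(3-methylbut-2-en-1-yl)-6-{[2-(trimethylsilyl)ethoxy]methoxy}phenyl]methyl}-3,3-dimethyloxirane | CC1(C)O[C@@H]1Cc1c(OCOCC[Si](C)(C)C)cc(OCOC)c(CC=C(C)C)c1OCOC | intermediate
14 | (2R)-1-[2,4-bis(methoxymethoxy)-3-(3-methylbut-2-en-1-yl)-6-{[2-(trimethylsilyl)ethoxy]methoxy}phenyl]-3-methylbut-3-en-2-ol | C=C(C)[C@H](O)Cc1c(OCOCC[Si](C)(C)C)cc(OCOC)c(CC=C(C)C)c1OCOC | intermediate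
15 | ethynyltrimethylsilane | C#C[Si](C)(C)C | starting material
16 | N-methoxy-N-methylcarbamoyl chloride | CON(C)C(=O)Cl | starting material
17 | lithium (trimethylsilyl)acetylide (in situ) | [Li]C#C[Si](C)(C)C | intermediate
18 | N-methoxy-N-methyl-3-(trimethylsilyl)prop-2-ynamide | CON(C)C(=O)C#C[Si](C)(C)C | intermediate
19 | dilithio derivative of 14: lithium alkoxide, ring lithiated at the last free position between OSEM and OMOM (in situ) | C=C(C)[C@H](O[Li])Cc1c(OCOCC[Si](C)(C)C)c([Li])c(OCOC)c(CC=C(C)C)c1OCOC | intermediate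
20 | chelated tetrahedral adduct of 19 with 18 (dilithium salt; new carbinol carbon unassigned; in situ) | C=C(C)[C@H](O[Li])Cc1c(OCOCC[Si](C)(C)C)c(C(O[Li])(N(C)OC)C#C[Si](C)(C)C)c(OCOC)c(CC=C(C)C)c1OCOC | intermediate
21 | 1-[3-[(2R)-2-hydroxy-3-methylbut-3-en-1-yl]-4,6-bis(methoxymethoxy)-5-(3-methylbut-2-en-1-yl)-2-{[2-(trimethylsilyl)ethoxy]methoxy}phenyl]-3-(trimethylsilyl)prop-2-yn-1-one | C=C(C)[C@H](O)Cc1c(OCOCC[Si](C)(C)C)c(C(=O)C#C[Si](C)(C)C)c(OCOC)c(CC=C(C)C)c1OCOC | intermediate
22 | (2E)-3-(diethylamino)-1-[3-[(2R)-2-hydroxy-3-methylbut-3-en-1-yl]-4,6-bis(methoxymethoxy)-5-(3-methylbut-2-en-1-yl)-2-{[2-(trimethylsilyl)ethoxy]methoxy}phenyl]prop-2-en-1-one (in situ) | C=C(C)[C@H](O)Cc1c(OCOCC[Si](C)(C)C)c(C(=O)/C=C/N(CC)CC)c(OCOC)c(CC=C(C)C)c1OCOC | intermediate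
23 | (2E)-3-(diethylamino)-1-[2-hydroxy-3-[(2R)-2-hydroxy-3-methylbut-3-en-1-yl]-4,6-bis(methoxymethoxy)-5-(3-methylbut-2-en-1-yl)phenyl]prop-2-en-1-one (in situ) | C=C(C)[C@H](O)Cc1c(O)c(C(=O)/C=C/N(CC)CC)c(OCOC)c(CC=C(C)C)c1OCOC | intermediate
24 | 8-[(2R)-2-hydroxy-3-methylbut-3-en-1-yl]-5,7-bis(methoxymethoxy)-6-(3-methylbut-2-en-1-yl)-4H-chromen-4-one | C=C(C)[C@H](O)Cc1c(OCOC)c(CC=C(C)C)c(OCOC)c2c(=O)ccoc12 | intermediate
25 | catechol (benzene-1,2-diol) | Oc1ccccc1O | starting material
26 | 1,2-bis(methoxymethoxy)benzene | COCOc1ccccc1OCOC | intermediate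
27 | 4-bromo-1,2-bis(methoxymethoxy)benzene | COCOc1ccc(Br)cc1OCOC | intermediate
28 | [3,4-bis(methoxymethoxy)phenyl]lithium (in situ) | [Li]c1ccc(OCOC)c(OCOC)c1 | intermediate
29 | lithium [3,4-bis(methoxymethoxy)phenyl]tri(propan-2-yloxy)borate (in situ) | [Li+].CC(C)O[B-](OC(C)C)(OC(C)C)c1ccc(OCOC)c(OCOC)c1 | intermediate
30 | [3,4-bis(methoxymethoxy)phenyl]boronic acid | COCOc1ccc(B(O)O)cc1OCOC | intermediate
31 | (2S)-2-[3,4-bis(methoxymethoxy)phenyl]-8-[(2R)-2-hydroxy-3-methylbut-3-en-1-yl]-5,7-bis(methoxymethoxy)-6-(3-methylbut-2-en-1-yl)-2,3-dihydro-4H-chromen-4-one | C=C(C)[C@H](O)Cc1c(OCOC)c(CC=C(C)C)c(OCOC)c2c1O[C@H](c1ccc(OCOC)c(OCOC)c1)CC2=O | intermediate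
32 | (2S)-2-(3,4-dihydroxyphenyl)-5,7-dihydroxy-8-[(2R)-2-hydroxy-3-methylbut-3-en-1-yl]-6-(3-methylbut-2-en-1-yl)-2,3-dihydro-4H-chromen-4-one | C=C(C)[C@H](O)Cc1c(O)c(CC=C(C)C)c(O)c2c1O[C@H](c1ccc(O)c(O)c1)CC2=O | target

## Step count and risks

Total step count: 16. Longest linear sequence: 10 steps (1, 2, 3, 4, 7, 8, 10, 11, 15, 16).

The three steps most likely to fail are step 15, step 7 and step 16.

For step 15 (the proposed new arylation), the electron-rich, fully substituted chromone may be too poor an acceptor or may ring-open. The fallback sets out from chromone 24, with bromide 27 as the aryl source, and comes back at 31. It uses known organocopper chemistry and gives up catalyst control. Bromide 27 is converted with Mg in THF into [3,4-bis(methoxymethoxy)phenyl]magnesium bromide F3 (3 equiv; the first equivalent is spent on the free alcohol and returns 26). F3 adds to 24 under CuBr·SMe2 catalysis with Me3SiCl at −78 °C to give the bis-silylated 2-aryl-4-(trimethylsilyloxy)-2H-chromene F4 as both C2 epimers. Aqueous citric acid hydrolyses F4 to 31 together with its (2R) epimer F5. Because the side-chain centre is fixed as R, 31 and F5 are diastereomers and are separated by preparative HPLC.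

For step 7 (coupling of a crowded aryllithium with the sensitive epoxy triflate 11), the fallback sets out from 8, lithiated as before to 12, and comes back at 14; it bypasses 13 and step 8. Aryllithium 12 is quenched with ethylene oxide to give 2-[2,4-bis(methoxymethoxy)-3-(3-methylbut-2-en-1-yl)-6-{[2-(trimethylsilyl)ethoxy]methoxy}phenyl]ethan-1-ol F1. Dess–Martin oxidation gives the corresponding arylacetaldehyde F2. An asymmetric Nozaki–Hiyama–Kishi alkenylation with 2-bromopropene (CrCl2, catalytic NiCl2, the chiral sulfonamide ligand antipode that gives the R carbinol, Et3N, THF) then delivers 14 directly. The stereocentre is thus made by reagent control at a carbonyl instead of being imported with the epoxide.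

For step 16 (four MOM ethers to be removed from a product with an isopropenyl carbinol, a prenyl group and an epimerisable C2), the fallback sets out from 31 and comes back at 32 without any protic acid. Me3SiOTf and 2,2'-bipyridyl in CH2Cl2 at 0 °C exchange the four aryl MOM ethers for trimethylsilyl ethers and silylate the alcohol, giving the pentakis(trimethylsilyl) ether F6. Water at rt then hydrolyses the silyl ethers to 32 at neutral pH.

## Further compounds

F1 | step 7 | 2-[2,4-bis(methoxymethoxy)-3-(3-methylbut-2-en-1-yl)-6-{[2-(trimethylsilyl)ethoxy]methoxy}phenyl]ethan-1-ol | OCCc1c(OCOCC[Si](C)(C)C)cc(OCOC)c(CC=C(C)C)c1OCOC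
F2 | step 7 | 2-[2,4-bis(methoxymethoxy)-3-(3-methylbut-2-en-1-yl)-6-{[2-(trimethylsilyl)ethoxy]methoxy}phenyl]acetaldehyde | O=CCc1c(OCOCC[Si](C)(C)C)cc(OCOC)c(CC=C(C)C)c1OCOC
F3 | step 15 | [3,4-bis(methoxymethoxy)phenyl]magnesium bromide | Br[Mg]c1ccc(OCOC)c(OCOC)c1
F4 | step 15 | 2-[3,4-bis(methoxymethoxy)phenyl]-5,7-bis(methoxymethoxy)-6-(3-methylbut-2-en-1-yl)-8-[(2R)-3-methyl-2-(trimethylsilyloxy)but-3-en-1-yl]-4-(trimethylsilyloxy)-2H-chromene (both C2 epimers) | C=C(C)[C@H](O[Si](C)(C)C)Cc1c(OCOC)c(CC=C(C)C)c(OCOC)c2c1OC(c1ccc(OCOC)c(OCOC)c1)C=C2O[Si](C)(C)C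
F5 | step 15 | (2R)-2-[3,4-bis(methoxymethoxy)phenyl]-8-[(2R)-2-hydroxy-3-methylbut-3-en-1-yl]-5,7-bis(methoxymethoxy)-6-(3-methylbut-2-en-1-yl)-2,3-dihydro-4H-chromen-4-one | C=C(C)[C@H](O)Cc1c(OCOC)c(CC=C(C)C)c(OCOC)c2c1O[C@@H](c1ccc(OCOC)c(OCOC)c1)CC2=O
F6 | step 16 | (2S)-2-[3,4-bis(trimethylsilyloxy)phenyl]-6-(3-methylbut-2-en-1-yl)-8-[(2R)-3-methyl-2-(trimethylsilyloxy)but-3-en-1-yl]-5,7-bis(trimethylsilyloxy)-2,3-dihydro-4H-chromen-4-one | C=C(C)[C@H](O[Si](C)(C)C)Cc1c(O[Si](C)(C)C)c(CC=C(C)C)c(O[Si](C)(C)C)c2c1O[C@H](c1ccc(O[Si](C)(C)C)c(O[Si](C)(C)C)c1)CC2=O
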